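**Retrosynthetic overview**

- The target is the (2S)-flavanone 10. Its C4 ketone is unmasked last from the spiro-1,3-dithiane 9, so the base-sensitive β-aryloxy ketone exists only at the end.
- Key disconnection: C3–C4 and O1–C8a are made together in a stereospecific formal (3+3) annulation. The C4–C4a–C8a unit of a lithiated 2-(2-fluoroaryl)-1,3-dithiane (acyl-anion carbon plus SNAr carbon) is inserted into the CH2–O bond of the enantiopure aryl oxirane 6. Ring C (the pyran ring) is the only ring formed; rings A and B come with the starting materials.
- Enabling feature: ring C is a β-aryloxy ketone. Its O1–C2–C3 triad is a ring-opened terminal epoxide and its C4–C4a–C8a triad is an ortho-fluorobenzaldehyde. The C8a–F carbon is meta to both ring-A methoxy groups (C5, C7), so no donor opposes the SNAr. C2 takes part in neither bond formation, so the epoxide configuration is carried over intact.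
- Oxirane 6 comes from 2',3',4'-trimethoxyacetophenone by α-bromination, CBS reduction and base closure. Dithiane 2 comes from 2-fluoro-4,6-dimethoxybenzaldehyde.

Key step: step 4

Remark: C2 of the target is (S); because CH2O and CH2Br outrank aryl in the CIP order, the spatially identical oxirane and bromohydrin carry the descriptor (R).
Remark: compounds 1 and 3 and all unnumbered reagents are taken as commercially available.

**Route**

Step 1
Reactants: 1 2-fluoro-4,6-dimethoxybenzaldehyde
Product: 2 2-(2-fluoro-4,6-dimethoxyphenyl)-1,3-dithiane
Conditions: HS(CH2)3SH, BF3·OEt2 (cat.), CH2Cl2, 0 °C → rt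
Reagents that add atoms: propane-1,3-dithiol, SCCCS
Why: Lewis-acid-catalysed dithioacetalisation of an aldehyde (the first stage of Corey–Seebach umpolung) is general, and the aryl fluoride and methyl ethers are inert to BF3·OEt2 at room temperature; no stereocentre is formed.

Step 2
Reactants: 3 1-(2,3,4-trimethoxyphenyl)ethan-1-one
Product: 4 2-bromo-1-(2,3,4-trimethoxyphenyl)ethan-1-one
Conditions: CuBr2 (2 equiv), EtOAc/CHCl3, reflux
Reagents that add atoms: copper(II) bromide, Br[Cu]Br
Why: Heterogeneous CuBr2 α-bromination of aryl methyl ketones runs through the enol and should favour the side chain over nuclear bromination of the acyl-deactivated trimethoxyarene.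

Step 3
Reactants: 4 2-bromo-1-(2,3,4-trimethoxyphenyl)ethan-1-one
Product: 6 (R)-2-(2,3,4-trimethoxyphenyl)oxirane, via (R)-bromohydrin 5 (not isolated)
Conditions: (R)-Me-CBS (10 mol %), BH3·SMe2, THF, 0 °C; MeOH quench; then 2 M aq. NaOH, THF/MeOH, rt
Reagents that add atoms: none
Why: In the Corey–Bakshi–Shibata reduction the aryl group takes the large-substituent position and CH2Br the small one, so the (R)-oxazaborolidine should deliver hydride to the Si face and set the (R)-carbinol centre, which is not touched when the alkoxide displaces the primary bromide in the intramolecular Williamson closure.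

Step 4
Reactants: 2 2-(2-fluoro-4,6-dimethoxyphenyl)-1,3-dithiane; 6 (R)-2-(2,3,4-trimethoxyphenyl)oxirane
Product: 9 (2S)-5,7-dimethoxy-2-(2,3,4-trimethoxyphenyl)spiro[chromane-4,2'-[1,3]dithiane], via lithiated dithiane 7 (not isolated), via lithium alkoxide 8 (not isolated)
Conditions: n-BuLi, THF, −78 → −30 °C; 6, −30 °C → rt; then KOt-Bu, DMSO, 70 °C (one pot)
Reagents that add atoms: none
Why: Deprotonation of the doubly sulfur-stabilised benzylic C–H of 2 gives the acyl-anion equivalent 7 (Corey–Seebach umpolung), which opens the strained oxirane 6 by SN2 attack at its unsubstituted CH2 carbon, forming the C3–C4 bond and releasing the C2 alkoxide 8; after Li-to-K exchange in DMSO this alkoxide displaces the ortho fluoride of ring A by intramolecular SNAr and forms the O1–C8a bond, so the net event is insertion of the C4–C4a–C8a unit into the CH2–O bond of the epoxide. The closest known reaction types are the alkylation of 2-lithio-2-aryl-1,3-dithianes with terminal epoxides and the base-mediated SNAr cyclisation of 3-(2-fluoroaryl)propanols to chromans. The pyran ring closes as a six-membered ring by attack of oxygen on an sp2 arene carbon (addition–elimination, formally 6-exo-trig with respect to the C8a=C8 bond, possibly concerted), and the quaternary spiro dithiane carbon favours the folded rotamer. No stereocentre is created: C2 is the oxirane methine carbon, takes part in neither bond formation and is not acidic under these conditions, so the (R)-epoxide is carried into the (2S) product with its spatial arrangement unchanged. The step needs terminal regioselectivity in the epoxide opening, secured by the SN2 bias of a bulky soft carbanion in Lewis-acid-free THF; site-selective metalation, secured by the much higher acidity of the dithiane C–H than of the ring C–H bonds; and fluoride rather than the C5 methoxy group as nucleofuge, secured by the far better SNAr leaving-group ability of fluoride and by its meta relationship to both methoxy donors.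

Step 5
Reactants: 9 (2S)-5,7-dimethoxy-2-(2,3,4-trimethoxyphenyl)spiro[chromane-4,2'-[1,3]dithiane]
Product: 10 (2S)-5,7-dimethoxy-2-(2,3,4-trimethoxyphenyl)chroman-4-one
Conditions: MeI (excess), CaCO3, MeCN/H2O (9:1), 45 °C
Reagents that add atoms: water, O
Why: In this alkylative dithiane hydrolysis, S-methylation gives a sulfonium ion that opens to a thionium ion strongly stabilised by the 2,4,6-trioxygenated ring A and is captured by water, while the non-oxidising, near-neutral medium should leave the electron-rich arenes and the C2 stereocentre (no base for retro-oxa-Michael opening) untouched.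

**Compound list**

1 | 2-fluoro-4,6-dimethoxybenzaldehyde | COc1cc(F)c(C=O)c(OC)c1 | starting material
2 | 2-(2-fluoro-4,6-dimethoxyphenyl)-1,3-dithiane | COc1cc(F)c(C2SCCCS2)c(OC)c1 | intermediate
3 | 1-(2,3,4-trimethoxyphenyl)ethan-1-one | CC(=O)c1ccc(OC)c(OC)c1OC | starting material
4 | 2-bromo-1-(2,3,4-trimethoxyphenyl)ethan-1-one | O=C(CBr)c1ccc(OC)c(OC)c1OC | intermediate
5 | (R)-2-bromo-1-(2,3,4-trimethoxyphenyl)ethan-1-ol | O[C@H](c1ccc(OC)c(OC)c1OC)CBr | intermediate
6 | (R)-2-(2,3,4-trimethoxyphenyl)oxirane | COc1ccc([C@@H]2CO2)c(OC)c1OC | intermediate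
7 | 2-(2-fluoro-4,6-dimethoxyphenyl)-2-lithio-1,3-dithiane | [Li]C1(c2c(F)cc(OC)cc2OC)SCCCS1 | intermediate
8 | lithium (S)-2-[2-(2-fluoro-4,6-dimethoxyphenyl)-1,3-dithian-2-yl]-1-(2,3,4-trimethoxyphenyl)ethan-1-olate | [Li+].[O-][C@H](c1ccc(OC)c(OC)c1OC)CC1(c2c(F)cc(OC)cc2OC)SCCCS1 | intermediate
9 | (2S)-5,7-dimethoxy-2-(2,3,4-trimethoxyphenyl)spiro[chromane-4,2'-[1,3]dithiane] | COc1cc(OC)c2c(c1)O[C@H](c1ccc(OC)c(OC)c1OC)CC21SCCCS1 | intermediate
10 | (2S)-5,7-dimethoxy-2-(2,3,4-trimethoxyphenyl)chroman-4-one | COc1cc(OC)c2c(c1)O[C@H](c1ccc(OC)c(OC)c1OC)CC2=O | target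

**Step count and risks**

Total step count: 5. Longest linear sequence: 4 steps (3 → 4 → 6 → 9 → 10).

Steps most likely to fail:

1. Step 4. Regiocontrol in the epoxide opening may be lost (attack at the benzylic carbon, or lithium-induced rearrangement of the electron-rich aryl oxirane). Ring lithiation next to fluorine may compete with dithiane deprotonation. The SNAr closure on a ring without an activating group may stall.
Fallback, setting out from 1 and 3 and returning at 10: the same two bonds are made at the flavone oxidation level, where the SNAr carbon is activated by the ortho carbonyl and no epoxide is involved. Aldehyde 1 is oxidised under Pinnick conditions (NaClO2, NaH2PO4, 2-methyl-2-butene, t-BuOH/H2O) to 2-fluoro-4,6-dimethoxybenzoic acid F1. This is converted with (COCl)2 and cat. DMF in CH2Cl2 into 2-fluoro-4,6-dimethoxybenzoyl chloride F2. The lithium enolate of 3 (LiHMDS, THF, −78 °C) is C-acylated by F2 in a crossed Claisen condensation to 1-(2-fluoro-4,6-dimethoxyphenyl)-3-(2,3,4-trimethoxyphenyl)propane-1,3-dione F3. Its enolate oxygen should displace fluoride on heating with K2CO3 in DMF (100 °C) to give 5,7-dimethoxy-2-(2,3,4-trimethoxyphenyl)-4H-chromen-4-one F4. Asymmetric hydrogenation of F4 (chiral Ru–NHC catalyst, H2, catalyst antipode chosen for the 2S series) should give the over-reduced cis alcohol (2S,4S)-5,7-dimethoxy-2-(2,3,4-trimethoxyphenyl)chroman-4-ol F5. Dess–Martin oxidation (CH2Cl2, NaHCO3, rt) then returns ketone 10 without touching C2.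

2. Step 3. Enantiofacial discrimination may be insufficient, because the ortho-methoxy group can bind borane and blur the size difference between the two ketone substituents. The electron-rich oxirane may also open under traces of acid during isolation.
Fallback, setting out from 4 and returning at 5: resolution replaces asymmetric catalysis. NaBH4 (MeOH, 0 °C) reduces 4 to racemic 2-bromo-1-(2,3,4-trimethoxyphenyl)ethan-1-ol F6. Lipase-catalysed transesterification (Burkholderia cepacia lipase, vinyl acetate, MTBE, rt) follows the empirical enantiopreference of lipases for aryl carbinols and should acylate the enantiomer with the aryl group in the large pocket, giving (S)-2-bromo-1-(2,3,4-trimethoxyphenyl)ethyl acetate F7. The (R)-bromohydrin 5 is left unreacted; the reaction is run past half conversion, 5 is separated by chromatography and closed with aqueous NaOH as in step 3.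

3. Step 5. S-alkylation and hydrolysis at the congested spiro thioketal may be incomplete, or the ring may open at the thionium stage (β-elimination of the aryloxide from C2) with erosion of configuration over the long reaction time.
Fallback, setting out from 9 and returning at 10: activation by S-oxidation replaces S-alkylation. NaIO4 (1 equiv, MeOH/H2O, 0 °C) should oxidise one sulfur chemoselectively to (2S)-5,7-dimethoxy-2-(2,3,4-trimethoxyphenyl)spiro[chromane-4,2'-[1,3]dithiane] 1'-oxide F8, used as the mixture of sulfoxide diastereomers. Dithioacetal S-oxides hydrolyse under mild aqueous acid (1 M HCl, THF, 0 °C → rt), which should give ketone 10 quickly and at low temperature.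

**Further compounds**

F1 | step 4 | 2-fluoro-4,6-dimethoxybenzoic acid | COc1cc(F)c(C(=O)O)c(OC)c1
F2 | step 4 | 2-fluoro-4,6-dimethoxybenzoyl chloride | COc1cc(F)c(C(=O)Cl)c(OC)c1
F3 | step 4 | 1-(2-fluoro-4,6-dimethoxyphenyl)-3-(2,3,4-trimethoxyphenyl)propane-1,3-dione | COc1cc(F)c(C(=O)CC(=O)c2ccc(OC)c(OC)c2OC)c(OC)c1
F4 | step 4 | 5,7-dimethoxy-2-(2,3,4-trimethoxyphenyl)-4H-chromen-4-one | COc1cc(OC)c2c(c1)oc(-c1ccc(OC)c(OC)c1OC)cc2=O
F5 | step 4 | (2S,4S)-5,7-dimethoxy-2-(2,3,4-trimethoxyphenyl)chroman-4-ol | COc1cc(OC)c2c(c1)O[C@H](c1ccc(OC)c(OC)c1OC)C[C@@H]2O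
F6 | step 3 | racemic 2-bromo-1-(2,3,4-trimethoxyphenyl)ethan-1-ol | OC(CBr)c1ccc(OC)c(OC)c1OC
F7 | step 3 | (S)-2-bromo-1-(2,3,4-trimethoxyphenyl)ethyl acetate | CC(=O)O[C@@H](c1ccc(OC)c(OC)c1OC)CBr
F8 | step 5 | (2S)-5,7-dimethoxy-2-(2,3,4-trimethoxyphenyl)spiro[chromane-4,2'-[1,3]dithiane] 1'-oxide | COc1cc(OC)c2c(c1)O[C@H](c1ccc(OC)c(OC)c1OC)CC21SCCCS1=O
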